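The route rests on cutting the C8–C14 bond, the link between two adjacent fully substituted carbons that sits inside both ring C and the γ-lactone O–C8–C14–C13–C27. Rings A/B and rings D/E are made separately, joined at C12–C13, and tied through the C27–O–C8 ester as a seven-membered enol lactone carrying an exocyclic C14 methylene and a ring B β-acyloxy enone (C6 ketone, C7=C8). A hydrogen-atom-transfer radical conjugate cyclization then forms C8–C14, closing ring C and contracting the enol lactone to the γ-lactone while setting C8 and C14. Ketone reduction and dehydration give the 5(10),6-diene.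

Key step: step 24

Remarks on the chemistry
- Atom labels are those of the D:B-friedooleanane skeleton for every intermediate (ring A: C1–C5, C10; ring B: C5–C10; C11–C12 on C9; C25 methyl on C9; C27 carboxyl on C13; C26 becomes the C14 methyl).
- The ring B 1,3-dione (C6, C8) is acidic and its C6 carbonyl would compete with C14 in carbonyl olefination. It is therefore carried as a 6,8-bis(silyloxy) unit and unveiled only after the C12–C13 union and the C14 methylenation.
- C27 is carried as an allyl ester, because basic hydrolysis would cleave the C3 benzoate first.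
- The enol ester of the key-step precursor is an acylating agent, so the key step is run without a primary alcohol solvent.
- Assumption: the C6 carbinol (from step 8) is an epimer mixture, and the ring A closure (step 11) may give some Δ1(10) olefin beside the Δ5(10) olefin that is drawn. All of these converge in step 22.

Step 1
Reactants: 1 2-methylcyclohexane-1,3-dione; 2 allyl bromide
Product: 3 2-allyl-2-methylcyclohexane-1,3-dione
Conditions: 1 M aq. NaOH, rt
Reagents that add atoms: none
Why: C-alkylation of the stabilized enolate of a 2-substituted cyclic 1,3-dione by a reactive allylic bromide makes the future C9 (methyl C25, allyl as the source of C11–C12) as a prochiral quaternary carbon.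

Step 2
Reactants: 3 2-allyl-2-methylcyclohexane-1,3-dione
Product: 4 (2R,3R)-2-allyl-3-hydroxy-2-methylcyclohexan-1-one
Conditions: (S)-2-methyl-CBS-oxazaborolidine (10 mol %), catecholborane, toluene, −78 °C
Reagents that add atoms: none
Why: Corey–Bakshi–Shibata reduction used as a desymmetrization: the (S)-catalyst, chosen by the usual large/small model with the quaternary carbon as the large group, should reduce one of the two enantiotopic carbonyl groups with hydride arriving anti to the allyl group, which fixes C9 (2R) and gives the 3R carbinol (future C8, hydroxyl cis to allyl).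

Step 3
Reactants: 4 (2R,3R)-2-allyl-3-hydroxy-2-methylcyclohexan-1-one
Product: 5 (2R,3R)-2-allyl-3-(tert-butyldimethylsilyloxy)-2-methylcyclohexan-1-one
Conditions: TBSOTf, 2,6-lutidine, CH2Cl2, −78 → 0 °C
Reagents that add atoms: tert-butyldimethylsilyl triflate, CC(C)(C)[Si](C)(C)OS(=O)(=O)C(F)(F)F
Why: Silyl ether formation on the hindered secondary alcohol protects the C8 oxygen for the oxidations and the organometallic addition that follow.

Step 4
Reactants: 5 (2R,3R)-2-allyl-3-(tert-butyldimethylsilyloxy)-2-methylcyclohexan-1-one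
Product: 6 (5R,6R)-6-allyl-5-(tert-butyldimethylsilyloxy)-6-methylcyclohex-2-en-1-one
Conditions: IBX, DMSO, 70 °C
Reagents that add atoms: none
Why: IBX-mediated α,β-dehydrogenation of the ketone; C9 is quaternary, so only the C5–C6 side can be desaturated.

Step 5
Reactants: 6 (5R,6R)-6-allyl-5-(tert-butyldimethylsilyloxy)-6-methylcyclohex-2-en-1-one; 7 5-bromo-2-methylpent-2-ene
Product: 9 (5R,6R)-6-allyl-5-(tert-butyldimethylsilyloxy)-6-methyl-1-(4-methylpent-3-enyl)cyclohex-2-en-1-ol (C10 carbinol epimers), via Grignard reagent 8 (not isolated)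
Conditions: 7, Mg, THF, rt; CeCl3, THF, −78 °C; then 6, −78 → 0 °C
Reagents that add atoms: none
Why: Grignard formation and cerium-mediated 1,2-addition to the hindered enone carbonyl attach the C1–C4 chain to C10; the carbinol configuration does not matter because this carbon becomes sp2 in step 6.

Step 6
Reactants: 9 (5R,6R)-6-allyl-5-(tert-butyldimethylsilyloxy)-6-methyl-1-(4-methylpent-3-enyl)cyclohex-2-en-1-ol
Product: 10 (4S,5R)-4-allyl-5-(tert-butyldimethylsilyloxy)-4-methyl-3-(4-methylpent-3-enyl)cyclohex-2-en-1-one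
Conditions: [C5H5NH][CrO3Cl] (pyridinium chlorochromate), NaOAc, 4 Å molecular sieves, CH2Cl2, rt
Reagents that add atoms: pyridinium chlorochromate, [O-][Cr](=O)(=O)Cl.c1cc[nH+]cc1
Why: Babler–Dauben oxidative transposition: the chromate ester of the tertiary allylic alcohol undergoes a [3,3] shift and oxidation, which moves oxygen to C6 and the double bond to C5=C10.

Step 7
Reactants: 10 (4S,5R)-4-allyl-5-(tert-butyldimethylsilyloxy)-4-methyl-3-(4-methylpent-3-enyl)cyclohex-2-en-1-one
Product: 11 (4S,5R)-4-allyl-5-(tert-butyldimethylsilyloxy)-3-[2-((2S)-3,3-dimethyloxiran-2-yl)ethyl]-4-methylcyclohex-2-en-1-one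
Conditions: enantiomer of the D-fructose-derived Shi ketone (30 mol %), KHSO5 (Oxone), K2CO3, Bu4NHSO4, MeCN–CH2(OMe)2–aq. Na2B4O7, 0 °C
Reagents that add atoms: potassium peroxymonosulfate KHSO5, [K+].[O-]S(=O)(=O)OO
Why: Shi asymmetric epoxidation (chiral dioxirane) of the electron-rich trisubstituted alkene, which leaves the enone and the monosubstituted allyl alkene untouched; the L-series ketone should give the (S)-epoxide that later becomes the 3β oxygen.

Step 8
Reactants: 11 (4S,5R)-4-allyl-5-(tert-butyldimethylsilyloxy)-3-[2-((2S)-3,3-dimethyloxiran-2-yl)ethyl]-4-methylcyclohex-2-en-1-one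
Product: 13 (4S,5R)-5-(tert-butyldimethylsilyloxy)-3-[2-((2S)-3,3-dimethyloxiran-2-yl)ethyl]-4-(2-hydroxyethyl)-4-methylcyclohex-2-en-1-ol (C6 carbinol epimers), via hydroxy enone 12 (not isolated)
Conditions: O3, CH2Cl2–MeOH, −78 °C; NaBH4, −78 → −20 °C; then CeCl3·7H2O, NaBH4, −40 °C
Reagents that add atoms: ozone, [O-][O+]=O
Why: Ozonolysis of the only electron-rich alkene left (the enone reacts far more slowly) shortens allyl to the C11–C12 unit, borohydride reduces the ozonide to the C12 alcohol, and Luche 1,2-reduction turns the C6 ketone into an allylic alcohol (epimers, re-oxidized in step 22) so that C5=C10 becomes a nucleophilic alkene.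

Step 9
Reactants: 13 diol (C12 primary alcohol, C6 allylic alcohol)
Product: 14 primary tosylate of 13 (C12–OTs; C6 hydroxyl free)
Conditions: TsCl (1.05 equiv), pyridine, CH2Cl2, 0 °C
Reagents that add atoms: 4-toluenesulfonyl chloride, Cc1ccc(cc1)S(=O)(=O)Cl
Why: Selective sulfonylation (tosylation) of the primary alcohol over the secondary allylic one installs the leaving group at C12.

Step 10
Reactants: 14 primary tosylate (C6 hydroxyl free)
Product: 15 C6 tert-butyldimethylsilyl ether of 14 (6ξ- and 8α-silyloxy groups, C12–OTs, (S)-epoxide)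
Conditions: TBSCl, imidazole, DMAP (cat.), CH2Cl2, rt
Reagents that add atoms: tert-butyldimethylsilyl chloride, CC(C)(C)[Si](C)(C)Cl
Why: Silyl ether formation masks the C6 hydroxyl, so that ring B carries no carbonyl group and no free hydroxyl through steps 11–19.

Step 11
Reactants: 15 epoxy olefin (6ξ,8α-bis-silyl ether, C12–OTs)
Product: 16 rings A/B alcohol: 3β-hydroxy-4,4,9β-trimethyl-6ξ,8α-bis(tert-butyldimethylsilyloxy)-9α-(2-tosyloxyethyl)-Δ5(10)-octalin
Conditions: MeAlCl2 (2 equiv), CH2Cl2, −78 °C
Reagents that add atoms: none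
Why: Lewis acid-promoted epoxy-olefin (cation–π) cyclization: the epoxide opens at its tertiary carbon C4, which is attacked by C5 of the trisubstituted C5=C10 alkene through a chair-like transition state to close ring A with the C3 oxygen kept in the S (β) configuration set in step 7, and the C10 cation loses a proton (from C5, or from C1 to give the Δ1(10) isomer that converges in step 22).

Step 12
Reactants: 16 rings A/B alcohol
Product: 17 rings A/B tosylate: 3β-benzoyloxy-4,4,9β-trimethyl-6ξ,8α-bis(tert-butyldimethylsilyloxy)-9α-(2-tosyloxyethyl)-Δ5(10)-octalin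
Conditions: BzCl, i-Pr2NEt, DMAP (cat.), CH2Cl2, 0 °C → rt
Reagents that add atoms: benzoyl chloride, O=C(Cl)c1ccccc1
Why: Acylation (benzoylation) of the only free hydroxyl installs the C3 benzoate of the target.

Step 13
Reactants: 18 3,3-dimethylcyclohexan-1-one
Product: 19 2,5,5-trimethylcyclohexan-1-one (racemic)
Conditions: LiN(i-Pr)2, THF, −78 °C; MeI
Reagents that add atoms: iodomethane, CI
Why: Kinetic enolate alkylation: deprotonation occurs at the α-carbon remote from the gem-dimethyl group, and methylation gives the racemic ketone whose stereocentre is re-set in step 14.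

Step 14
Reactants: 19 2,5,5-trimethylcyclohexan-1-one; 20 (S)-1-phenylethylamine; 21 methyl vinyl ketone
Product: 24 (R)-2,5,5-trimethyl-2-(3-oxobutyl)cyclohexan-1-one, via ketimine 22 (not isolated), via alkylated ketimine 23 (not isolated)
Conditions: 20, TsOH (cat.), toluene, reflux (Dean–Stark); then 21, THF, 40 °C; then 10% aq. AcOH, rt
Reagents that add atoms: none
Why: Michael addition of the more substituted secondary enamine tautomer of the chiral ketimine to the enone (first half of an asymmetric Robinson annulation); the (S)-phenylethyl group shields one face so that the C17 quaternary centre should form with the R configuration, and mild acid releases the 1,5-diketone and the amine.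

Step 15
Reactants: 24 (R)-2,5,5-trimethyl-2-(3-oxobutyl)cyclohexan-1-one
Product: 25 (4aR)-4a,7,7-trimethyl-4,4a,5,6,7,8-hexahydronaphthalen-2(3H)-one
Conditions: NaOMe, MeOH, 60 °C
Reagents that add atoms: none
Why: Intramolecular aldol condensation completes the Robinson annulation (ring D enone) without touching the C17 stereocentre.

Step 16
Reactants: 25 (4aR)-4a,7,7-trimethyl-4,4a,5,6,7,8-hexahydronaphthalen-2(3H)-one
Product: 26 (4aR,8aS)-4a,7,7-trimethyloctahydronaphthalen-2(1H)-one (cis-fused)
Conditions: H2 (1 atm), Pd/C, EtOAc, rt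
Reagents that add atoms: none
Why: Heterogeneous hydrogenation should deliver hydrogen to C18 from the face anti to the axial C20 methyl, that is syn to the angular C17 methyl, giving the cis ring fusion (18β-H).

Step 17
Reactants: 26 (4aR,8aS)-4a,7,7-trimethyloctahydronaphthalen-2(1H)-one; 27 diallyl carbonate
Product: 28 allyl (4aR,8aS)-4a,7,7-trimethyl-2-oxodecahydronaphthalene-1-carboxylate (C13 epimers and enol)
Conditions: NaH, 27, THF, reflux; AcOH quench
Reagents that add atoms: none
Why: Crossed Claisen acylation under equilibrating conditions; a cis-fused 2-decalone enolizes toward the ring fusion (as 5β-3-keto steroids do), so the allyl ester (C27) should be introduced at C13.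

Step 18
Reactants: 28 allyl β-keto ester of rings D/E; 17 rings A/B tosylate
Product: 29 allyl 3β-benzoyloxy-6ξ,8α-bis(tert-butyldimethylsilyloxy)-14-oxo-26-nor-8,14-seco-D:B-friedoolean-5(10)-en-27-oate
Conditions: Cs2CO3, NaI, DMF, 50 °C
Reagents that add atoms: none
Why: C-alkylation of the caesium enolate of the β-keto ester by the primary iodide formed in situ (Finkelstein exchange) creates the C13 quaternary centre; the electrophile should enter on the convex β face of the cis-fused bicycle, the face taken by electrophiles at C4 of 5β-3-keto steroids, so that C12 is β and C27 is α.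

Step 19
Reactants: 29 14-oxo allyl ester
Product: 30 allyl 3β-benzoyloxy-6ξ,8α-bis(tert-butyldimethylsilyloxy)-8,14-seco-D:B-friedooleana-5(10),14(26)-dien-27-oate
Conditions: Zn, CH2Br2, TiCl4, THF–CH2Cl2, 0 °C → rt
Reagents that add atoms: dibromomethane, BrCBr
Why: Lombardo methylenation, a non-basic carbonyl olefination suited to hindered enolizable ketones and inert to the allyl and benzoate esters, installs the C14 exocyclic methylene (C26).

Step 20
Reactants: 30 allyl ester with C14 methylene
Product: 31 3β-benzoyloxy-6ξ,8α-bis(tert-butyldimethylsilyloxy)-8,14-seco-D:B-friedooleana-5(10),14(26)-dien-27-oic acid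
Conditions: Pd(PPh3)4 (5 mol %), PhSiH3, CH2Cl2, rt
Reagents that add atoms: none
Why: Palladium-catalysed allyl transfer to hydride (Tsuji–Trost deallylation) frees the hindered C27 acid under neutral conditions, before any 1,3-dione enolate is present to compete for the allyl group.

Step 21
Reactants: 31 bis-silyl ether acid
Product: 32 3β-benzoyloxy-6ξ,8α-dihydroxy-8,14-seco-D:B-friedooleana-5(10),14(26)-dien-27-oic acid
Conditions: HF·pyridine, pyridine, THF, 0 °C → rt
Reagents that add atoms: none
Why: Fluoride-mediated desilylation removes both silyl ethers under buffered conditions that spare the benzoate and the 1,1-disubstituted alkene.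

Step 22
Reactants: 32 diol acid
Product: 33 3β-benzoyloxy-6,8-dioxo-8,14-seco-D:B-friedooleana-5(10),14(26)-dien-27-oic acid
Conditions: Dess–Martin periodinane, pyridine, CH2Cl2, 0 °C → rt; then Et3N
Reagents that add atoms: none
Why: Dess–Martin oxidation of both secondary alcohols gives the ring B 1,3-dione, and brief base treatment moves any Δ1(10) double bond into conjugation (C5=C10), so that all isomers carried since step 8 converge on one ene-dione.

Step 23
Reactants: 33 ene-dione acid
Product: 35 3β-benzoyloxy-6-oxo-8,14-seco-D:B-friedooleana-5(10),7,14(26)-trien-27,8-olide (seven-membered enol lactone), via acyl fluoride 34 (not isolated)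
Conditions: cyanuric fluoride, pyridine, CH2Cl2, 0 °C; then i-Pr2NEt, CH2Cl2 (high dilution), rt
Reagents that add atoms: none
Why: Acid fluoride formation is selective for the carboxylic acid, and intramolecular O-acylation of the 1,3-dione enol (enol lactonization) can reach only O8, through a seven-membered ring, since O6 would require a bridged nine-membered ring.

Step 24
Reactants: 35 seven-membered enol lactone with C14 methylene
Product: 36 3β-benzoyloxy-6-oxo-D:B-friedoolean-5(10)-en-27,8α-olide
Conditions: Fe(acac)3 (30 mol %), Ph(i-PrO)SiH2, THF–i-PrOH (20:1), 40 °C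
Reagents that add atoms: none
Why: Fe(acac)3 and the silane generate an iron hydride that transfers a hydrogen atom to the terminal carbon (C26) of the electron-rich 1,1-disubstituted alkene, giving the C14 methyl group and a tertiary C14 radical, which adds to C8, the β-carbon of the ring B β-acyloxy enone, after which the C7 α-keto radical is reduced and protonated (Mukaiyama-type hydrogen-atom transfer followed by a Giese reaction, the known iron/silane reductive alkene–enone coupling used to join two quaternary carbons). The single new bond closes the γ-lactone (C14–C13–C27–O–C8) in a 5-exo-trig mode and ring C (C14–C13–C12–C11–C9–C8) in a 6-exo-trig mode. C14 is set by the two-atom C27–O tether, which sits on the α face of ring D at C13 and can deliver C8 only to that face, leaving the new methyl β. C8 is set by the C9 centre through the C9–C11–C12 chain, which leaves C9 on the α face of ring B and closes ring C as a trans-fused chair, so that the C8 oxygen ends up α. The step needs chemoselective hydrogen-atom transfer to the C14 methylene, secured because the other two alkenes (C5=C10 and C7=C8) are conjugated and electron-poor, and attack at C8 rather than C10, secured by the short ester tether. An alkoxysilane in THF with only a little i-PrOH replaces a primary alcohol solvent so that the enol ester is not solvolysed.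

Step 25
Reactants: 36 pentacyclic keto lactone
Product: 37 3β-benzoyloxy-6ξ-hydroxy-D:B-friedoolean-5(10)-en-27,8α-olide
Conditions: NaBH4, CeCl3·7H2O, MeOH–THF, −40 °C
Reagents that add atoms: none
Why: Luche 1,2-reduction of the conjugated C6 ketone gives the allylic alcohol without touching the benzoate or the lactone; either C6 epimer can be used because C7 carries two hydrogens.

Step 26
Reactants: 37 allylic alcohol
Product: 38 3β-benzoyloxy-D:B-friedooleana-5(10),6-dien-27,8α-olide (target)
Conditions: Burgess reagent, benzene, 50 °C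
Reagents that add atoms: none
Why: Burgess dehydration: the C6 sulfamate undergoes syn elimination with a C7 hydrogen, the only β-hydrogens available (C5 is sp2), to give the C6=C7 bond conjugated with C5=C10.

Compound list
1 | 2-methylcyclohexane-1,3-dione | CC1C(=O)CCCC1=O | starting material
2 | allyl bromide | C=CCBr | starting material
3 | 2-allyl-2-methylcyclohexane-1,3-dione | C=CCC1(C)C(=O)CCCC1=O | intermediate
4 | (2R,3R)-2-allyl-3-hydroxy-2-methylcyclohexan-1-one | C=CC[C@]1(C)[C@H](O)CCCC1=O | intermediate
5 | (2R,3R)-2-allyl-3-(tert-butyldimethylsilyloxy)-2-methylcyclohexan-1-one | C=CC[C@]1(C)[C@H](O[Si](C)(C)C(C)(C)C)CCCC1=O | intermediate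
6 | (5R,6R)-6-allyl-5-(tert-butyldimethylsilyloxy)-6-methylcyclohex-2-en-1-one | C=CC[C@]1(C)[C@H](O[Si](C)(C)C(C)(C)C)CC=CC1=O | intermediate
7 | 5-bromo-2-methylpent-2-ene | CC(C)=CCCBr | starting material
8 | (4-methylpent-3-enyl)magnesium bromide | CC(C)=CCC[Mg]Br | intermediate
9 | (5R,6R)-6-allyl-5-(tert-butyldimethylsilyloxy)-6-methyl-1-(4-methylpent-3-enyl)cyclohex-2-en-1-ol (C10 carbinol epimers) | C=CC[C@]1(C)[C@H](O[Si](C)(C)C(C)(C)C)CC=CC1(O)CCC=C(C)C | intermediate
10 | (4S,5R)-4-allyl-5-(tert-butyldimethylsilyloxy)-4-methyl-3-(4-methylpent-3-enyl)cyclohex-2-en-1-one | C=CC[C@]1(C)[C@H](O[Si](C)(C)C(C)(C)C)CC(=O)C=C1CCC=C(C)C | intermediate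
11 | (4S,5R)-4-allyl-5-(tert-butyldimethylsilyloxy)-3-[2-((2S)-3,3-dimethyloxiran-2-yl)ethyl]-4-methylcyclohex-2-en-1-one | C=CC[C@]1(C)[C@H](O[Si](C)(C)C(C)(C)C)CC(=O)C=C1CC[C@@H]2OC2(C)C | intermediate
12 | (4S,5R)-5-(tert-butyldimethylsilyloxy)-3-[2-((2S)-3,3-dimethyloxiran-2-yl)ethyl]-4-(2-hydroxyethyl)-4-methylcyclohex-2-en-1-one | OCC[C@]1(C)[C@H](O[Si](C)(C)C(C)(C)C)CC(=O)C=C1CC[C@@H]2OC2(C)C | intermediate
13 | (4S,5R)-5-(tert-butyldimethylsilyloxy)-3-[2-((2S)-3,3-dimethyloxiran-2-yl)ethyl]-4-(2-hydroxyethyl)-4-methylcyclohex-2-en-1-ol (C6 carbinol epimers) | OCC[C@]1(C)[C@H](O[Si](C)(C)C(C)(C)C)CC(O)C=C1CC[C@@H]2OC2(C)C | intermediate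
14 | primary (C12) tosylate of 13, C6 hydroxyl free | Cc1ccc(cc1)S(=O)(=O)OCC[C@]2(C)[C@H](O[Si](C)(C)C(C)(C)C)CC(O)C=C2CC[C@@H]3OC3(C)C | intermediate
15 | C6 tert-butyldimethylsilyl ether of 14 | Cc1ccc(cc1)S(=O)(=O)OCC[C@]2(C)[C@H](O[Si](C)(C)C(C)(C)C)CC(O[Si](C)(C)C(C)(C)C)C=C2CC[C@@H]3OC3(C)C | intermediate
16 | rings A/B alcohol: 3β-hydroxy-4,4,9β-trimethyl-6ξ,8α-bis(tert-butyldimethylsilyloxy)-9α-(2-tosyloxyethyl)-Δ5(10)-octalin | Cc1ccc(cc1)S(=O)(=O)OCC[C@]2(C)[C@H](O[Si](C)(C)C(C)(C)C)CC(O[Si](C)(C)C(C)(C)C)C3=C2CC[C@H](O)C3(C)C | intermediate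
17 | rings A/B tosylate: 3β-benzoyloxy-4,4,9β-trimethyl-6ξ,8α-bis(tert-butyldimethylsilyloxy)-9α-(2-tosyloxyethyl)-Δ5(10)-octalin | Cc1ccc(cc1)S(=O)(=O)OCC[C@]2(C)[C@H](O[Si](C)(C)C(C)(C)C)CC(O[Si](C)(C)C(C)(C)C)C3=C2CC[C@H](OC(=O)c4ccccc4)C3(C)C | intermediate
18 | 3,3-dimethylcyclohexan-1-one | CC1(C)CCCC(=O)C1 | starting material
19 | 2,5,5-trimethylcyclohexan-1-one (racemic) | CC1CCC(C)(C)CC1=O | intermediate
20 | (S)-1-phenylethylamine | C[C@H](N)c1ccccc1 | starting material
21 | methyl vinyl ketone | CC(=O)C=C | starting material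
22 | ketimine of 19 with 20 | C[C@H](N=C1CC(C)(C)CCC1C)c1ccccc1 | intermediate
23 | alkylated ketimine (Michael adduct, C17 R) | C[C@H](N=C1CC(C)(C)CC[C@]1(C)CCC(C)=O)c1ccccc1 | intermediate
24 | (R)-2,5,5-trimethyl-2-(3-oxobutyl)cyclohexan-1-one | CC1(C)CC[C@](C)(CCC(C)=O)C(=O)C1 | intermediate
25 | (4aR)-4a,7,7-trimethyl-4,4a,5,6,7,8-hexahydronaphthalen-2(3H)-one | CC1(C)CC[C@]2(C)CCC(=O)C=C2C1 | intermediate
26 | (4aR,8aS)-4a,7,7-trimethyloctahydronaphthalen-2(1H)-one | CC1(C)CC[C@]2(C)CCC(=O)C[C@@H]2C1 | intermediate
27 | diallyl carbonate | C=CCOC(=O)OCC=C | starting material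
28 | allyl (4aR,8aS)-4a,7,7-trimethyl-2-oxodecahydronaphthalene-1-carboxylate | CC1(C)CC[C@]2(C)CCC(=O)C(C(=O)OCC=C)[C@@H]2C1 | intermediate
29 | allyl 3β-benzoyloxy-6ξ,8α-bis(tert-butyldimethylsilyloxy)-14-oxo-26-nor-8,14-seco-D:B-friedoolean-5(10)-en-27-oate | CC1(C)CC[C@]2(C)CCC(=O)[C@](CC[C@]3(C)[C@H](O[Si](C)(C)C(C)(C)C)CC(O[Si](C)(C)C(C)(C)C)C4=C3CC[C@H](OC(=O)c5ccccc5)C4(C)C)(C(=O)OCC=C)[C@@H]2C1 | intermediate
30 | allyl 3β-benzoyloxy-6ξ,8α-bis(tert-butyldimethylsilyloxy)-8,14-seco-D:B-friedooleana-5(10),14(26)-dien-27-oate | CC1(C)CC[C@]2(C)CCC(=C)[C@](CC[C@]3(C)[C@H](O[Si](C)(C)C(C)(C)C)CC(O[Si](C)(C)C(C)(C)C)C4=C3CC[C@H](OC(=O)c5ccccc5)C4(C)C)(C(=O)OCC=C)[C@@H]2C1 | intermediate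
31 | 3β-benzoyloxy-6ξ,8α-bis(tert-butyldimethylsilyloxy)-8,14-seco-D:B-friedooleana-5(10),14(26)-dien-27-oic acid | CC1(C)CC[C@]2(C)CCC(=C)[C@](CC[C@]3(C)[C@H](O[Si](C)(C)C(C)(C)C)CC(O[Si](C)(C)C(C)(C)C)C4=C3CC[C@H](OC(=O)c5ccccc5)C4(C)C)(C(O)=O)[C@@H]2C1 | intermediate
32 | 3β-benzoyloxy-6ξ,8α-dihydroxy-8,14-seco-D:B-friedooleana-5(10),14(26)-dien-27-oic acid | CC1(C)CC[C@]2(C)CCC(=C)[C@](CC[C@]3(C)[C@H](O)CC(O)C4=C3CC[C@H](OC(=O)c5ccccc5)C4(C)C)(C(O)=O)[C@@H]2C1 | intermediate
33 | 3β-benzoyloxy-6,8-dioxo-8,14-seco-D:B-friedooleana-5(10),14(26)-dien-27-oic acid | CC1(C)CC[C@]2(C)CCC(=C)[C@](CC[C@]3(C)C(=O)CC(=O)C4=C3CC[C@H](OC(=O)c5ccccc5)C4(C)C)(C(O)=O)[C@@H]2C1 | intermediate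
34 | acyl fluoride of 33 | CC1(C)CC[C@]2(C)CCC(=C)[C@](CC[C@]3(C)C(=O)CC(=O)C4=C3CC[C@H](OC(=O)c5ccccc5)C4(C)C)(C(F)=O)[C@@H]2C1 | intermediate
35 | 3β-benzoyloxy-6-oxo-8,14-seco-D:B-friedooleana-5(10),7,14(26)-trien-27,8-olide (seven-membered enol lactone) | CC1(C)CC[C@]2(C)CCC(=C)[C@@]3(CC[C@]4(C)C(=CC(=O)C5=C4CC[C@H](OC(=O)c6ccccc6)C5(C)C)OC3=O)[C@@H]2C1 | intermediate
36 | 3β-benzoyloxy-6-oxo-D:B-friedoolean-5(10)-en-27,8α-olide | CC1(C)CC[C@]2(C)CC[C@]3(C)[C@@]45CC(=O)C6=C(CC[C@H](OC(=O)c7ccccc7)C6(C)C)[C@]4(C)CC[C@@]3(C(=O)O5)[C@@H]2C1 | intermediate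
37 | 3β-benzoyloxy-6ξ-hydroxy-D:B-friedoolean-5(10)-en-27,8α-olide | CC1(C)CC[C@]2(C)CC[C@]3(C)[C@@]45CC(O)C6=C(CC[C@H](OC(=O)c7ccccc7)C6(C)C)[C@]4(C)CC[C@@]3(C(=O)O5)[C@@H]2C1 | intermediate
38 | 3β-benzoyloxy-D:B-friedooleana-5(10),6-dien-27,8α-olide | CC1(C)CC[C@]2(C)CC[C@]3(C)[C@@]45C=CC6=C(CC[C@H](OC(=O)c7ccccc7)C6(C)C)[C@]4(C)CC[C@@]3(C(=O)O5)[C@@H]2C1 | target

Total step count: 26. Longest linear sequence: 21 steps (steps 1–12, then 18–26).

Steps most likely to fail

Step 24 (key step). The C14 radical may be reduced before it reaches C8, which amounts to plain hydrogenation of the methylene, and the enol ester may be cleaved under the reaction conditions. The fallback generates the same tertiary radical by halogen-atom abstraction instead of hydrogen-atom transfer. It sets out from 35: dry HBr in CH2Cl2 at −78 °C should add in the Markovnikov sense to the C14 methylene to give the tertiary C14 bromide F1. Slow addition of (Me3Si)3SiH with Et3B/O2 in benzene at room temperature would then form the C14 radical, which closes onto C8 in a reductive Giese cyclization. The fallback comes back to the route at 36.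

Step 18. The electrophile may approach the concave α face of the cis-fused enolate, giving the C13 epimer, or react at the enolate oxygen. The fallback reverses the order in which the two C13 substituents arrive, so that the carboxyl carbon, not C12, enters along the preferred trajectory. It sets out from 28 and 17: the alkylation is run as in step 18, the allyl ester of the crude product is removed with Pd(PPh3)4 and morpholine, and the β-keto acid is decarboxylated on warming to give the 13-alkyl ketone F2. Me3SiI and (Me3Si)2NH would convert this into the more substituted trimethylsilyl enol ether F3. CsF under CO2 in DMF, followed by allyl bromide, would carboxylate C13 and re-form the allyl ester. The fallback comes back to the route at 29.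

Step 11. The Lewis acid-complexed epoxide may rearrange to a ketone or an allylic alcohol before the ring closes, and the C10 carbocation may undergo 1,2-shifts from the neighbouring quaternary C9. The fallback changes the ring closure from the cationic to the radical manifold. It sets out from 15: Cp2TiCl (from Cp2TiCl2 and Mn dust) in THF would open the epoxide homolytically to the tertiary C4 radical, which adds to C5 in a 6-endo mode; the C10 radical is trapped by a second Cp2TiCl and lost by β-hydride elimination. The fallback comes back to the route at 16 and makes no new compound (F0).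

Further compounds
F1 | step 24 | tertiary C14 bromide (HBr adduct of 35) | CC1(C)CC[C@]2(C)CCC(C)(Br)[C@@]3(CC[C@]4(C)C(=CC(=O)C5=C4CC[C@H](OC(=O)c6ccccc6)C5(C)C)OC3=O)[C@@H]2C1
F2 | step 18 | 13-alkyl ketone (29 without its allyloxycarbonyl group, C13 epimers) | CC1(C)CC[C@]2(C)CCC(=O)C(CC[C@]3(C)[C@H](O[Si](C)(C)C(C)(C)C)CC(O[Si](C)(C)C(C)(C)C)C4=C3CC[C@H](OC(=O)c5ccccc5)C4(C)C)[C@@H]2C1
F3 | step 18 | trimethylsilyl enol ether of F2 (C13=C14) | CC1(C)CC[C@]2(C)CCC(O[Si](C)(C)C)=C(CC[C@]3(C)[C@H](O[Si](C)(C)C(C)(C)C)CC(O[Si](C)(C)C(C)(C)C)C4=C3CC[C@H](OC(=O)c5ccccc5)C4(C)C)[C@@H]2C1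
F0 | step 11 | none | none
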